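**Plan**

1. Retrosynthetic cuts: C4–C4a (aryl–acyl bond of ring C, made last of the ring bonds), C3–C1' (ring B to C3), O1–C2 (aryl ether), the C3–H bond (traced back to a temporary C3–O bond) and the two aryl–prenyl bonds.
2. Forward: a ring A phenol with the prenyl group para to the free OH and MOM ethers on the future O5/O7 is iodinated and O-alkylated with ethyl bromopyruvate (C2–C3–C4). The ketone is then attacked by the ortho carbon of the ring B phenol, and the ester lactonises onto that phenol.
3. The resulting 1-benzofuran-2-one (bond O2'–C4, not in the target) stores C4 as an aryl ester and masks the 2'-OH. Iodine–magnesium exchange at C4a then closes ring C on C4 and opens the lactone in the same event.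
4. Enabling features: O2' is 1,4-related to C4 through C2'–C1'–C3, so C4 can be held in a five-membered aryl lactone. In ring A, O1 (on C8a) is para to the C6 prenyl group between the C5 and C7 oxygens, so C4a and C8 are equivalent in the precursor and the 6-prenyl pattern needs no regiochemical choice.
5. Stereochemistry: the temporary C3–OH (the pyruvate ketone oxygen) keeps C3 non-enolisable during ring closure. As its acetate it is removed with SmI2, and ligand-controlled protonation of the samarium enolate sets (3S); only a mild deprotection follows.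

Key step: step 9

Assumption: the target descriptor read from the SMILES is (3S); which BINAPO antipode delivers it in step 11 is an empirical matter, and both antipodes are available.

**Route**

Step 1
Reactants: 1 phloroglucinol (benzene-1,3,5-triol); 2 chloromethyl methyl ether
Product: 3 3,5-bis(methoxymethoxy)phenol
Conditions: MOMCl (2.0 equiv), i-Pr2NEt (2.2 equiv), DMF, 0 °C → rt; chromatographic separation, mono-ether recycled
Reagents that add atoms: chloromethyl methyl ether, COCCl
Why: Base-mediated O-alkylation (Williamson-type MOM protection) of three equivalent phenols should give the bis-ether as the main, separable fraction of a statistical mixture and leaves the one OH that becomes O1; no stereocenter is formed.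

Step 2
Reactants: 3 3,5-bis(methoxymethoxy)phenol; 4 chlorotri(propan-2-yl)silane
Product: 5 [3,5-bis(methoxymethoxy)phenoxy]tri(propan-2-yl)silane
Conditions: TIPSCl (1.1 equiv), imidazole (1.2 equiv), DMF, rt
Reagents that add atoms: chlorotri(propan-2-yl)silane, CC(C)[Si](Cl)(C(C)C)C(C)C
Why: Silyl ether formation at the only free phenol should be clean, and the bulky TIPS group later shields its two ortho positions from metalation.

Step 3
Reactants: 5 [3,5-bis(methoxymethoxy)phenoxy]tri(propan-2-yl)silane; 6 1-bromo-3-methylbut-2-ene (prenyl bromide)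
Product: 8 [3,5-bis(methoxymethoxy)-4-(3-methylbut-2-en-1-yl)phenoxy]tri(propan-2-yl)silane, via aryllithium 7 (not isolated)
Conditions: n-BuLi (1.2 equiv), THF, 0 °C; then CuBr·SMe2 (10 mol %), prenyl bromide, −78 °C → rt
Reagents that add atoms: 1-bromo-3-methylbut-2-ene, CC(C)=CCBr
Why: Directed ortho-metalation occurs at the carbon flanked by the two coordinating MOM ethers and remote from the TIPS group, and copper-assisted SN2 alkylation of the aryllithium by the primary allylic bromide should place the prenyl group para to the silyloxy oxygen.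

Step 4
Reactants: 8 [3,5-bis(methoxymethoxy)-4-(3-methylbut-2-en-1-yl)phenoxy]tri(propan-2-yl)silane
Product: 9 3,5-bis(methoxymethoxy)-4-(3-methylbut-2-en-1-yl)phenol
Conditions: TBAF (1.1 equiv), THF, 0 °C; aq. NH4Cl
Reagents that add atoms: none
Why: Fluoride-induced Si–O cleavage (desilylation) should release the phenol while the MOM ethers and the alkene are inert.

Step 5
Reactants: 9 3,5-bis(methoxymethoxy)-4-(3-methylbut-2-en-1-yl)phenol; 10 N-iodosuccinimide
Product: 11 2-iodo-3,5-bis(methoxymethoxy)-4-(3-methylbut-2-en-1-yl)phenol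
Conditions: NIS (1.0 equiv), CH2Cl2, −40 → 0 °C, dark
Reagents that add atoms: N-iodosuccinimide, O=C1CCC(=O)N1I
Why: Electrophilic aromatic iodination of the phloroglucinol-type phenol should be much faster than attack on the trisubstituted alkene, and because the two open ring positions are equivalent, one equivalent of NIS can give only one mono-iodide.

Step 6
Reactants: 11 2-iodo-3,5-bis(methoxymethoxy)-4-(3-methylbut-2-en-1-yl)phenol; 12 ethyl 3-bromo-2-oxopropanoate (ethyl bromopyruvate)
Product: 13 ethyl 3-[2-iodo-3,5-bis(methoxymethoxy)-4-(3-methylbut-2-en-1-yl)phenoxy]-2-oxopropanoate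
Conditions: K2CO3 (1.1 equiv), acetone, 0 °C → rt; used without acidic work-up
Reagents that add atoms: ethyl 3-bromo-2-oxopropanoate, CCOC(=O)C(=O)CBr
Why: Williamson ether synthesis by SN2 displacement of the highly reactive α-keto bromide by the phenoxide forms the O1–C2 bond and brings in C2, C3 and C4 in one piece.

Step 7
Reactants: 14 4-bromo-3-methoxyphenol; 15 tributyl(3-methylbut-2-en-1-yl)stannane
Product: 16 3-methoxy-4-(3-methylbut-2-en-1-yl)phenol
Conditions: Pd(PPh3)4 (5 mol %), DMF, 100 °C
Reagents that add atoms: tributyl(3-methylbut-2-en-1-yl)stannane, CCCC[Sn](CCCC)(CCCC)CC=C(C)C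
Why: Stille coupling (oxidative addition of the aryl bromide, allyl transfer from tin, reductive elimination at the unsubstituted allyl terminus) should give the linear prenyl arene, and free phenols are tolerated.

Step 8
Reactants: 13 ethyl 3-[2-iodo-3,5-bis(methoxymethoxy)-4-(3-methylbut-2-en-1-yl)phenoxy]-2-oxopropanoate; 16 3-methoxy-4-(3-methylbut-2-en-1-yl)phenol
Product: 19 rac-3-hydroxy-3-{[2-iodo-3,5-bis(methoxymethoxy)-4-(3-methylbut-2-en-1-yl)phenoxy]methyl}-6-methoxy-5-(3-methylbut-2-en-1-yl)-1-benzofuran-2(3H)-one, via magnesium phenoxide 17 (not isolated), via hydroxy ester alkoxide 18 (not isolated)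
Conditions: 16, EtMgBr (1.0 equiv), Et2O, 0 °C; solvent exchange to CH2Cl2; 13, 0 °C → rt, then 40 °C; aq. NH4Cl
Reagents that add atoms: none
Why: In this ortho-specific hydroxyalkylation of a magnesium phenoxide the chelated keto ester is attacked by the less hindered ortho carbon (para to OMe) in a Friedel–Crafts-type addition and the o-hydroxyaryl hydroxy ester should lactonise to the five-membered aryl lactone; the C3 carbinol stereocenter forms without control (racemate) and is removed in step 11.

Step 9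
Reactants: 19 rac-3-hydroxy-3-{[2-iodo-3,5-bis(methoxymethoxy)-4-(3-methylbut-2-en-1-yl)phenoxy]methyl}-6-methoxy-5-(3-methylbut-2-en-1-yl)-1-benzofuran-2(3H)-one
Product: 22 rac-3-hydroxy-3-[2-hydroxy-4-methoxy-5-(3-methylbut-2-en-1-yl)phenyl]-5,7-bis(methoxymethoxy)-6-(3-methylbut-2-en-1-yl)-2,3-dihydro-4H-chromen-4-one, via arylmagnesium alkoxide 20 (not isolated), via hemiketal dialkoxide 21 (not isolated)
Conditions: i-PrMgCl·LiCl (2.2 equiv), THF, −30 → 0 °C; aq. NH4Cl at 0 °C
Reagents that add atoms: none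
Why: i-PrMgCl first deprotonates the tertiary OH and then exchanges the only aryl iodide for magnesium; the aryl carbanion at C4a, held six atoms from the lactone carbonyl C4 through O1–C2–C3, adds to it and the tetrahedral intermediate 21 expels the ring B phenoxide, so the C4–C4a bond closes ring C while the temporary O2'–C4 lactone bond breaks. The closest known reaction type is the Parham cyclization, that is, halogen–metal exchange followed by intramolecular acylation of the arylmetal by an ester, here an aryl lactone. Ring C closes in the 6-exo-trig mode and the five-membered lactone opens by acyl–oxygen cleavage. No stereocenter is created: the quaternary C3 carbinol is carried through as a racemate and erased in step 11, its role here being to leave C3 without an acidic hydrogen so that neither enolisation nor β-elimination of the O1 aryloxide can compete. The step needs chemoselectivity (exchange only at C–I, attack only at the lactone), secured by the absence of any other halide or electrophilic carbonyl and by the magnesium alkoxide masking the OH, and regioselectivity (bond to C4a, not C8), fixed in step 5 where iodine entered one of two equivalent positions ortho to O1.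

Step 10
Reactants: 22 rac-3-hydroxy-3-[2-hydroxy-4-methoxy-5-(3-methylbut-2-en-1-yl)phenyl]-5,7-bis(methoxymethoxy)-6-(3-methylbut-2-en-1-yl)-2,3-dihydro-4H-chromen-4-one; 23 acetic anhydride
Product: 24 rac-2-[3-acetoxy-5,7-bis(methoxymethoxy)-6-(3-methylbut-2-en-1-yl)-4-oxo-3,4-dihydro-2H-chromen-3-yl]-5-methoxy-4-(3-methylbut-2-en-1-yl)phenyl acetate
Conditions: Ac2O (4 equiv), Et3N, DMAP (0.2 equiv), CH2Cl2, rt → 40 °C
Reagents that add atoms: acetic anhydride, CC(=O)OC(C)=O
Why: DMAP-catalysed acylation should esterify both the phenol (removing an internal proton source) and the tertiary α-ketol (turning C3–O into a reductively cleavable leaving group).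

Step 11
Reactants: 24 rac-2-[3-acetoxy-5,7-bis(methoxymethoxy)-6-(3-methylbut-2-en-1-yl)-4-oxo-3,4-dihydro-2H-chromen-3-yl]-5-methoxy-4-(3-methylbut-2-en-1-yl)phenyl acetate
Product: 26 2-[(3S)-5,7-bis(methoxymethoxy)-6-(3-methylbut-2-en-1-yl)-4-oxo-3,4-dihydro-2H-chromen-3-yl]-5-methoxy-4-(3-methylbut-2-en-1-yl)phenyl acetate, via samarium enolate 25 (not isolated)
Conditions: SmI2 (2.2 equiv), BINAPO [2,2'-bis(diphenylphosphoryl)-1,1'-binaphthyl, one antipode, 2.4 equiv], Ph3COH (1.5 equiv), THF, −78 → −45 °C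
Reagents that add atoms: none
Why: Reductive cleavage of the α-acyloxy ketone by SmI2 (ketyl formation, loss of acetate, second electron transfer) gives the samarium enolate, and its enantioselective protonation by trityl alcohol within the chiral BINAPO–samarium complex sets the C3–H stereocenter, the ligand antipode being chosen so that the (3S) ketone results.

Step 12
Reactants: 26 2-[(3S)-5,7-bis(methoxymethoxy)-6-(3-methylbut-2-en-1-yl)-4-oxo-3,4-dihydro-2H-chromen-3-yl]-5-methoxy-4-(3-methylbut-2-en-1-yl)phenyl acetate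
Product: 27 (3S)-5,7-dihydroxy-3-[2-hydroxy-4-methoxy-5-(3-methylbut-2-en-1-yl)phenyl]-6-(3-methylbut-2-en-1-yl)-2,3-dihydro-4H-chromen-4-one
Conditions: HCl (1.25 M in MeOH), MeOH/THF, 0 °C → rt, monitored and stopped at full conversion
Reagents that add atoms: none
Why: Acid-catalysed acetal exchange of the two MOM ethers and methanolysis of the aryl acetate should unmask the three phenols, while the tertiary C3–H of the hindered aryl ketone enolises only slowly in dilute acid at or below room temperature, so the configuration and the prenyl groups should be retained.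

**Compound list**

1 | phloroglucinol (benzene-1,3,5-triol) | Oc1cc(O)cc(O)c1 | starting material
2 | chloromethyl methyl ether | COCCl | starting material
3 | 3,5-bis(methoxymethoxy)phenol | COCOc1cc(O)cc(OCOC)c1 | intermediate
4 | chlorotri(propan-2-yl)silane | CC(C)[Si](Cl)(C(C)C)C(C)C | starting material
5 | [3,5-bis(methoxymethoxy)phenoxy]tri(propan-2-yl)silane | COCOc1cc(O[Si](C(C)C)(C(C)C)C(C)C)cc(OCOC)c1 | intermediate
6 | 1-bromo-3-methylbut-2-ene | CC(C)=CCBr | starting material
7 | 2,6-bis(methoxymethoxy)-4-[tri(propan-2-yl)silyloxy]phenyllithium (formed in situ) | COCOc1cc(O[Si](C(C)C)(C(C)C)C(C)C)cc(OCOC)c1[Li] | intermediate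
8 | [3,5-bis(methoxymethoxy)-4-(3-methylbut-2-en-1-yl)phenoxy]tri(propan-2-yl)silane | COCOc1cc(O[Si](C(C)C)(C(C)C)C(C)C)cc(OCOC)c1CC=C(C)C | intermediate
9 | 3,5-bis(methoxymethoxy)-4-(3-methylbut-2-en-1-yl)phenol | COCOc1cc(O)cc(OCOC)c1CC=C(C)C | intermediate
10 | N-iodosuccinimide | O=C1CCC(=O)N1I | starting material
11 | 2-iodo-3,5-bis(methoxymethoxy)-4-(3-methylbut-2-en-1-yl)phenol | COCOc1cc(O)c(I)c(OCOC)c1CC=C(C)C | intermediate
12 | ethyl 3-bromo-2-oxopropanoate | CCOC(=O)C(=O)CBr | starting material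
13 | ethyl 3-[2-iodo-3,5-bis(methoxymethoxy)-4-(3-methylbut-2-en-1-yl)phenoxy]-2-oxopropanoate | CCOC(=O)C(=O)COc1cc(OCOC)c(CC=C(C)C)c(OCOC)c1I | intermediate
14 | 4-bromo-3-methoxyphenol | COc1cc(O)ccc1Br | starting material
15 | tributyl(3-methylbut-2-en-1-yl)stannane | CCCC[Sn](CCCC)(CCCC)CC=C(C)C | starting material
16 | 3-methoxy-4-(3-methylbut-2-en-1-yl)phenol | COc1cc(O)ccc1CC=C(C)C | intermediate
17 | bromomagnesium 3-methoxy-4-(3-methylbut-2-en-1-yl)phenoxide (formed in situ) | COc1cc(O[Mg]Br)ccc1CC=C(C)C | intermediate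
18 | bromomagnesium alkoxide of racemic ethyl 2-hydroxy-2-[2-hydroxy-4-methoxy-5-(3-methylbut-2-en-1-yl)phenyl]-3-[2-iodo-3,5-bis(methoxymethoxy)-4-(3-methylbut-2-en-1-yl)phenoxy]propanoate (formed in situ) | CCOC(=O)C(O[Mg]Br)(COc1cc(OCOC)c(CC=C(C)C)c(OCOC)c1I)c1cc(CC=C(C)C)c(OC)cc1O | intermediate
19 | rac-3-hydroxy-3-{[2-iodo-3,5-bis(methoxymethoxy)-4-(3-methylbut-2-en-1-yl)phenoxy]methyl}-6-methoxy-5-(3-methylbut-2-en-1-yl)-1-benzofuran-2(3H)-one | O=C1Oc2cc(OC)c(CC=C(C)C)cc2C1(O)COc1cc(OCOC)c(CC=C(C)C)c(OCOC)c1I | intermediate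
20 | chloromagnesium alkoxide of 19 carrying MgCl in place of iodine (formed in situ) | O=C1Oc2cc(OC)c(CC=C(C)C)cc2C1(O[Mg]Cl)COc1cc(OCOC)c(CC=C(C)C)c(OCOC)c1[Mg]Cl | intermediate
21 | tetracyclic bis(chloromagnesium) hemiketal alkoxide, chromane fused to 2,3-dihydrobenzofuran through C3 and C4 (formed in situ) | COCOc1cc2OCC3(O[Mg]Cl)c4cc(CC=C(C)C)c(OC)cc4OC3(O[Mg]Cl)c2c(OCOC)c1CC=C(C)C | intermediate
22 | rac-3-hydroxy-3-[2-hydroxy-4-methoxy-5-(3-methylbut-2-en-1-yl)phenyl]-5,7-bis(methoxymethoxy)-6-(3-methylbut-2-en-1-yl)-2,3-dihydro-4H-chromen-4-one | COCOc1cc2OCC(O)(c3cc(CC=C(C)C)c(OC)cc3O)C(=O)c2c(OCOC)c1CC=C(C)C | intermediate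
23 | acetic anhydride | CC(=O)OC(C)=O | starting material
24 | rac-2-[3-acetoxy-5,7-bis(methoxymethoxy)-6-(3-methylbut-2-en-1-yl)-4-oxo-3,4-dihydro-2H-chromen-3-yl]-5-methoxy-4-(3-methylbut-2-en-1-yl)phenyl acetate | COCOc1cc2OCC(OC(C)=O)(c3cc(CC=C(C)C)c(OC)cc3OC(C)=O)C(=O)c2c(OCOC)c1CC=C(C)C | intermediate
25 | diiodosamarium enolate (C3=C4–O–SmI2) of the 2'-acetoxy-5,7-bis(methoxymethoxy) isoflavanone (formed in situ) | COCOc1cc2OCC(c3cc(CC=C(C)C)c(OC)cc3OC(C)=O)=C(O[Sm](I)I)c2c(OCOC)c1CC=C(C)C | intermediate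
26 | 2-[(3S)-5,7-bis(methoxymethoxy)-6-(3-methylbut-2-en-1-yl)-4-oxo-3,4-dihydro-2H-chromen-3-yl]-5-methoxy-4-(3-methylbut-2-en-1-yl)phenyl acetate | COc1cc(OC(C)=O)c([C@H]2COc3cc(OCOC)c(CC=C(C)C)c(OCOC)c3C2=O)cc1CC=C(C)C | intermediate
27 | (3S)-5,7-dihydroxy-3-[2-hydroxy-4-methoxy-5-(3-methylbut-2-en-1-yl)phenyl]-6-(3-methylbut-2-en-1-yl)-2,3-dihydro-4H-chromen-4-one | COc1cc(O)c([C@H]2COc3cc(O)c(CC=C(C)C)c(O)c3C2=O)cc1CC=C(C)C | target

**Step count and risks**

Total step count: 12. Longest linear sequence: 11 (steps 1 to 6, then 8 to 12, from phloroglucinol).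

Steps most likely to fail:

Step 8. The keto ester 13 may enolise under the basic magnesium phenoxide, its ketone may be captured by the tethered electron-rich ring A instead of ring B, or attack may occur at the ortho position between OH and OMe. The fallback reverses the order of bond formation. Starting from phenol 16, the magnesium phenoxide 17 is added to ethyl bromopyruvate 12 itself (CH2Cl2, 0 °C → rt), a ketone that carries no competing arene. The ortho adduct, the bromomagnesium alkoxide of ethyl 3-bromo-2-hydroxy-2-[2-hydroxy-4-methoxy-5-(3-methylbut-2-en-1-yl)phenyl]propanoate F1, should lactonise to 3-(bromomethyl)-3-hydroxy-6-methoxy-5-(3-methylbut-2-en-1-yl)-1-benzofuran-2(3H)-one F2. Treatment of F2 with iodophenol 11 and K2CO3 in acetone should close the bromohydrin to the spiro-epoxide 6-methoxy-5-(3-methylbut-2-en-1-yl)spiro[1-benzofuran-3,2'-oxiran]-2-one F3, which the phenoxide of 11 opens at the CH2 terminus. The route is rejoined at lactone 19.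

Step 11. Facial discrimination in the protonation of the samarium enolate may be insufficient, or the liberated ketone may be over-reduced. The fallback separates deoxygenation from stereocontrol. Starting from diacetate 24, SmI2 with MeOH in THF at −78 °C gives, through enolate 25, racemic 2-[5,7-bis(methoxymethoxy)-6-(3-methylbut-2-en-1-yl)-4-oxo-3,4-dihydro-2H-chromen-3-yl]-5-methoxy-4-(3-methylbut-2-en-1-yl)phenyl acetate F4. Asymmetric transfer hydrogenation with dynamic kinetic resolution (RuCl(p-cymene)[(S,S)-TsDPEN] or its antipode, HCO2H/Et3N, 40 °C; C3 equilibrates through the enol while one enantiomer is reduced faster) should give the cis alcohol 2-[(3S,4S)-4-hydroxy-5,7-bis(methoxymethoxy)-6-(3-methylbut-2-en-1-yl)-3,4-dihydro-2H-chromen-3-yl]-5-methoxy-4-(3-methylbut-2-en-1-yl)phenyl acetate F5. Buffered Dess–Martin oxidation (NaHCO3, CH2Cl2, 0 °C) removes the C4 stereocenter and keeps C3, rejoining the route at 26.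

Step 12. Acid-catalysed enolisation may erode the C3 configuration while the MOM ethers are cleaved. The fallback moves the acidic MOM removal to a stage where C3 is quaternary and makes the last step neutral. Starting from 22, HCl in MeOH gives racemic 3,5,7-trihydroxy-3-[2-hydroxy-4-methoxy-5-(3-methylbut-2-en-1-yl)phenyl]-6-(3-methylbut-2-en-1-yl)-2,3-dihydro-4H-chromen-4-one F6. Exhaustive acetylation (Ac2O, Et3N, DMAP) gives the racemic tetraacetate 3-[2-acetoxy-4-methoxy-5-(3-methylbut-2-en-1-yl)phenyl]-6-(3-methylbut-2-en-1-yl)-4-oxo-3,4-dihydro-2H-chromene-3,5,7-triyl triacetate F7. Reductive cleavage and protonation under the conditions of step 11 proceed through the diiodosamarium enolate of the 5,7,2'-triacetoxy isoflavanone F8 to (3S)-3-[2-acetoxy-4-methoxy-5-(3-methylbut-2-en-1-yl)phenyl]-6-(3-methylbut-2-en-1-yl)-4-oxo-3,4-dihydro-2H-chromene-5,7-diyl diacetate F9. Neutral deacetylation of the aryl acetates (NH4OAc, aqueous MeOH, rt) then gives the target 27.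

Further compounds
F1 | step 8 | bromomagnesium alkoxide of racemic ethyl 3-bromo-2-hydroxy-2-[2-hydroxy-4-methoxy-5-(3-methylbut-2-en-1-yl)phenyl]propanoate | CCOC(=O)C(O[Mg]Br)(CBr)c1cc(CC=C(C)C)c(OC)cc1O
F2 | step 8 | rac-3-(bromomethyl)-3-hydroxy-6-methoxy-5-(3-methylbut-2-en-1-yl)-1-benzofuran-2(3H)-one | O=C1Oc2cc(OC)c(CC=C(C)C)cc2C1(O)CBr
F3 | step 8 | rac-6-methoxy-5-(3-methylbut-2-en-1-yl)spiro[1-benzofuran-3,2'-oxiran]-2-one | O=C1Oc2cc(OC)c(CC=C(C)C)cc2C13CO3
F4 | step 11 | rac-2-[5,7-bis(methoxymethoxy)-6-(3-methylbut-2-en-1-yl)-4-oxo-3,4-dihydro-2H-chromen-3-yl]-5-methoxy-4-(3-methylbut-2-en-1-yl)phenyl acetate | COc1cc(OC(C)=O)c(C2COc3cc(OCOC)c(CC=C(C)C)c(OCOC)c3C2=O)cc1CC=C(C)C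
F5 | step 11 | 2-[(3S,4S)-4-hydroxy-5,7-bis(methoxymethoxy)-6-(3-methylbut-2-en-1-yl)-3,4-dihydro-2H-chromen-3-yl]-5-methoxy-4-(3-methylbut-2-en-1-yl)phenyl acetate | COc1cc(OC(C)=O)c([C@H]2COc3cc(OCOC)c(CC=C(C)C)c(OCOC)c3[C@H]2O)cc1CC=C(C)C
F6 | step 12 | rac-3,5,7-trihydroxy-3-[2-hydroxy-4-methoxy-5-(3-methylbut-2-en-1-yl)phenyl]-6-(3-methylbut-2-en-1-yl)-2,3-dihydro-4H-chromen-4-one | Oc1cc2OCC(O)(c3cc(CC=C(C)C)c(OC)cc3O)C(=O)c2c(O)c1CC=C(C)C
F7 | step 12 | rac-3-[2-acetoxy-4-methoxy-5-(3-methylbut-2-en-1-yl)phenyl]-6-(3-methylbut-2-en-1-yl)-4-oxo-3,4-dihydro-2H-chromene-3,5,7-triyl triacetate | CC(=O)Oc1cc2OCC(OC(C)=O)(c3cc(CC=C(C)C)c(OC)cc3OC(C)=O)C(=O)c2c(OC(C)=O)c1CC=C(C)C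
F8 | step 12 | diiodosamarium enolate (C3=C4–O–SmI2) of the 5,7,2'-triacetoxy isoflavanone | CC(=O)Oc1cc2OCC(c3cc(CC=C(C)C)c(OC)cc3OC(C)=O)=C(O[Sm](I)I)c2c(OC(C)=O)c1CC=C(C)C
F9 | step 12 | (3S)-3-[2-acetoxy-4-methoxy-5-(3-methylbut-2-en-1-yl)phenyl]-6-(3-methylbut-2-en-1-yl)-4-oxo-3,4-dihydro-2H-chromene-5,7-diyl diacetate | COc1cc(OC(C)=O)c([C@H]2COc3cc(OC(C)=O)c(CC=C(C)C)c(OC(C)=O)c3C2=O)cc1CC=C(C)C
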